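## The problem

1. The target (35) is two bicyclic halves on an ethano bridge. With squalene-type numbering, ring A is the oxepane O1–C2–C3–C4–C5–C6–C7, ring B the cyclohexane C6–C11, C12–C13 the bridge, ring C the cycloheptene C14–C15–C16–C17–C18–C22–C23 and ring D the cyclopentane C18–C22; methyls sit on C2 (two), C6, C10, C15, C19 and C23 (two).
2. Rings A/B are trans-fused with five stereocentres (C3 acetate, quaternary C6, C7, C11, and the tertiary carbinol C10 whose hydroxyl is axial and syn to the C6 methyl). Rings C/D are cis-fused with four (allylic carbinol C16, C18, tertiary carbinol C19, C22).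
3. The two clusters are separated by the bridge and by the flat tetrasubstituted C14=C15 olefin, so neither can relay configuration to the other; each half must be made as one enantiomer and then joined.
4. Both ring systems resist closure: ring A needs a tertiary ether bond (C2–O–C7) beside the quaternary C6, and ring C is a seven-membered ring whose tetrasubstituted olefin is wedged between the quaternary C23 and C16.
5. Within each half the centres can control each other. Two epoxide carbons (C3, C7) can fix C6 and C11 through a chair closure, and the axial C6 methyl can then steer a nucleophile at C10. In the right half one centre on ring D can fix C18, C19 and C22, because a short tether allows only the cis fusion.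
6. The feature that makes the key step possible is the oxygen pattern of rings A and B. The ring-A oxygen links the gem-dimethyl carbon C2 to C7, C3 bears oxygen, and the quaternary C6 is bonded to C11 next to the oxygenated C10. This is what remains when a (3R,6R,7R)-2,3;6,7-diepoxide (8) is opened first by its own internal epoxide oxygen at C2 and then by a C10=C11 enol π-bond at C6.
7. A second feature serves the union: C14 and the C16 oxygen stand 1,3 across the methyl-bearing C15. This is the retron of a 2-methyl-1,3-diketone whose C14 carbonyl, blocked on one side by C23, can accept the bridge carbon C13.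
8. Sensitive points are the two tertiary alcohols (elimination), the allylic C16 carbinol (ionisation under acid), and the single acetate, which must go onto C3 when no other secondary hydroxyl is free.

## Retrosynthesis

**35 ⇒ 34 ⇒ 33 ⇒ 32.** The C16–H bond is cut first, leading to enone 34. With C16 still a ketone, C3–OH is the only secondary hydroxyl of triol 33, so acetylation needs no protecting-group play. Triol 33 comes from the silyl-protected enone 32. The forward reduction must deliver hydride to the concave face, which calls for reagent control.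

**32 ⇒ 14 + 29.** The C13–C14 σ-bond and the C14=C15 π-bond are cut together (alkylative enone transposition). Cutting C12–C13 or C11–C12 instead would be an sp3–sp3 coupling that needs auxiliary groups and leaves the tetrasubstituted olefin to be made separately. A cross-coupling at C14 is not chosen because sulfonylation of dione 27 would go to the less hindered oxygen on C16. The precursors are two bicycles, iodide 14 (five stereocentres) and vinylogous ester 29 (three). The forward step demands 1,2-addition to the hindered C14 carbonyl.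

**14 ⇒ 13 ⇒ 12 ⇒ 11 ⇒ 10.** The C10–CH3 bond is cut. A water-terminated cation–olefin closure would put the C10 hydroxyl equatorial; the target has it axial, which is the result of equatorial methyl addition to a C10 ketone shielded by the C6 methyl. Ketone 10 already carries C12–C13 as a protected hydroxyethyl group.

**10 ⇒ 8 (key).** The C2–O1 and C6–C11 bonds are cut at once, so bicyclic 10 becomes the acyclic diepoxy enol silane 8. Closing ring A onto a ready-made ring B would mean a separate tertiary etherification with exo/endo ambiguity. The cascade asks for endo opening at C2 and attack at C6, both tertiary centres.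

**8 ⇒ 7 ⇒ 6 ⇒ 4 + 5; 4 ⇒ 1 + 2.** The enol silane is traced to enone 7 because only 1,4-hydrosilylation fixes the enol double bond between C10 and C11. The epoxides come from triene 6 by reagent-controlled epoxidation. The C11=C12 bond is cut to phosphonate 4 and aldehyde 5, and C8–C9 to geranyl bromide 1 and phosphonate 2.

**29 ⇒ 28 ⇒ 27 ⇒ 25.** The C17–C18 bond is cut: ring C closes when the terminal carbanion of the diketone dianion opens the ring-D epoxide. Cutting C15–C16 (Claisen) would first need a cis-1,2-disubstituted cyclopentane built by an intermolecular attack syn to a bulky neighbour. The chosen cut gives ring C, C18 and the C19 carbinol from a monocyclic precursor.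

**25 ⇒ 23 ⇒ 22 ⇒ 21.** C15–C16 (acylation), the epoxide oxygen and C14–C15 (ethyl addition) are cut in turn. Because C23 is quaternary, each enolisation and the dianion formation can go only one way.

**21 ⇒ 19 ⇒ 16 + 17; 16 ⇒ 15.** The C22–C23 bond is cut by a [3,3] shift. The Ireland–Claisen rearrangement of ester 19 builds the quaternary C23 and transfers the carbinol chirality of 16 to C22. Alcohol 16 is the ring-closing-metathesis product of linalool 15, whose C2–C6 and C3-methyl become C18–C22 and the C19 methyl.

## Roads not taken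

**Alternative 1:** (the most obvious) Cut the saturated bridge bond C12–C13 between two finished bicycles. The forward key step is alkylation of the lithiated sulfone A1 (rings A/B) with allylic bromide A2 (rings C/D), then reductive desulfonylation. Each bicycle would be made by stepwise closures: ring A by hydroxy-epoxide etherification onto a preformed ring B, ring C by metathesis or ring expansion. The chosen plan is better for three reasons:
- The sulfone is installed and removed without leaving anything the target needs.
- A2 already contains the tetrasubstituted olefin, so the hardest feature of ring C is not addressed by the union.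
- Desulfonylation beside an allylic system risks olefin migration, and the stepwise ring A needs an etherification at a tertiary carbon with exo/endo competition.

**Alternative 2:** Cut C18–C22 and C14–C23 at once, imitating the presumed biogenesis of rings C/D. The forward key step is Lewis-acid treatment (for example EtAlCl2) of the cross-conjugated dienone A3, made from (R)-linalool. The C22=C23 olefin attacks the activated C18, and the C23 cation is to be captured by C14 in a cationic (5+2) closure to enone A4. It would give both rings, the quaternary C23 and the enone in one step. It is set aside on mechanistic grounds: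
- The U-shaped pentadienyl cation needed can also close on itself by 4π electrocyclisation to a cyclopentenone.
- After the first bond the C23 cation faces a 2-oxydiene whose nucleophilic sites are C17 and oxygen, not C14, so proton loss, a dihydropyran or a cyclobutane are the likely outcomes.
- The C18/C22 configuration would rest on one acyclic centre.

**Alternative 3:** Cut the C16–O bond with transposition of the olefin (retro-ene), a likely biogenetic origin of the 16-hydroxy-Δ14 unit. The forward key step is a singlet-oxygen (Schenck) ene reaction on the Δ15 olefin A5, followed by reduction of hydroperoxide A6 to 35. It is set aside because: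
- A5 has the same four rings plus an extra stereocentre at C14, so nothing is simplified.
- Its trisubstituted olefin offers three sets of allylic hydrogens (C14–H, the C15 methyl, C17–H2), and neither the regiochemistry nor the facial selectivity can be secured by the substrate.
- In the chosen plan the Δ14 olefin and the C16 oxygen come with the bond that joins the halves.

Key step: step 5

Remark (assumption): (S)-(+)-linalool (15) is taken as purchasable in high enantiomeric purity; the commoner (R)-enantiomer would give the mirror-image ring C/D half.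

## Route

Step 1
Reactants: 1 geranyl bromide [(2E)-1-bromo-3,7-dimethylocta-2,6-diene]; 2 dimethyl (2-oxopropyl)phosphonate
Product: 4 dimethyl [(5E)-6,10-dimethyl-2-oxoundeca-5,9-dien-1-yl]phosphonate, via phosphonate dianion 3 (not isolated)
Conditions: 2, NaH, THF, 0 °C; n-BuLi, 0 °C; then 1, 0 °C → rt; aq. NH4Cl
Reagents that add atoms: none
Why: γ-Alkylation of a β-ketophosphonate dianion: the more basic terminal carbanion of 3 displaces the allylic bromide (SN2) and forms C8–C9 without touching the (E)-olefin.

Step 2
Reactants: 4 dimethyl [(5E)-6,10-dimethyl-2-oxoundeca-5,9-dien-1-yl]phosphonate; 5 (benzyloxy)acetaldehyde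
Product: 6 (2E,7E)-1-(benzyloxy)-8,12-dimethyltrideca-2,7,11-trien-4-one
Conditions: LiCl, i-Pr2NEt, MeCN, rt
Reagents that add atoms: none
Why: Horner–Wadsworth–Emmons olefination under mild LiCl/amine conditions should give the (E)-enone and brings in C12–C13 with its protected oxygen; the enone is the handle that later fixes enolisation of the C10 ketone towards C11.

Step 3
Reactants: 6 (2E,7E)-1-(benzyloxy)-8,12-dimethyltrideca-2,7,11-trien-4-one
Product: 7 (2E)-1-(benzyloxy)-6-[(2R,3R)-3-{2-[(2R)-3,3-dimethyloxiran-2-yl]ethyl}-3-methyloxiran-2-yl]hex-2-en-4-one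
Conditions: D-fructose-derived Shi ketone (1,2:4,5-di-O-isopropylidene-β-D-erythro-2,3-hexodiulo-2,6-pyranose, 0.6 equiv), Oxone (2KHSO5·KHSO4·K2SO4), K2CO3, Bu4NHSO4, MeCN/CH2(OMe)2/aq. Na2B4O7 buffer (pH 10.5), 0 °C
Reagents that add atoms: potassium peroxymonosulfate (KHSO5, the oxidant in Oxone), [K+].[O-]S(=O)(=O)OO
Why: Shi asymmetric epoxidation: the chiral dioxirane attacks the two electron-rich trisubstituted olefins through the spiro transition state and leaves the electron-poor enone alone. Every epoxide carbon (C3; C6 and C7) is expected with R configuration, which sets the absolute configuration of the whole left half.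

Step 4
Reactants: 7 (2E)-1-(benzyloxy)-6-[(2R,3R)-3-{2-[(2R)-3,3-dimethyloxiran-2-yl]ethyl}-3-methyloxiran-2-yl]hex-2-en-4-one
Product: 8 triethyl{[(3Z)-6-(benzyloxy)-1-[(2R,3R)-3-{2-[(2R)-3,3-dimethyloxiran-2-yl]ethyl}-3-methyloxiran-2-yl]hex-3-en-3-yl]oxy}silane
Conditions: Et3SiH, RhCl(PPh3)3 (1 mol%), benzene, 50 °C
Reagents that add atoms: triethylsilane, CC[SiH](CC)CC
Why: Rhodium-catalysed 1,4-hydrosilylation of an enone with a monohydrosilane gives the silyl enol ether regiospecifically (C10=C11, mainly Z), which no deprotonation of the saturated ketone could do; trisubstituted epoxides and the benzyl ether are inert to these neutral conditions.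

Step 5
Reactants: 8 triethyl{[(3Z)-6-(benzyloxy)-1-[(2R,3R)-3-{2-[(2R)-3,3-dimethyloxiran-2-yl]ethyl}-3-methyloxiran-2-yl]hex-3-en-3-yl]oxy}silane
Product: 10 (3R,5aR,6R,9aR)-6-[2-(benzyloxy)ethyl]-3-[(tert-butyldimethylsilyl)oxy]-2,2,5a-trimethyloctahydro-1-benzoxepin-7(2H)-one, via bicyclic epoxonium triflate 9 (not isolated)
Conditions: TBSOTf (1.3 equiv), 2,6-di-tert-butyl-4-methylpyridine, CH2Cl2, −78 °C; aq. NaHCO3
Reagents that add atoms: tert-butyldimethylsilyl trifluoromethanesulfonate, CC(C)(C)[Si](C)(C)OS(=O)(=O)C(F)(F)F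
Why: The silyl triflate silylates the oxygen of the terminal epoxide, the oxygen of the 6,7-epoxide then attacks the tertiary C2 to give the bicyclic epoxonium ion 9, and C11 of the enol silane opens 9 at the tertiary C6, after which the triethylsilyl group leaves and the C10 ketone appears. The closest known reaction type is the Lewis-acid-promoted tandem oxa-/carbacyclisation of 1,5-diepoxides ended by enol silanes or allylsilanes, an offshoot of epoxy-polyene cyclisation. Ring A closes in the endo mode at the terminal epoxide (attack on C2 gives a six-membered epoxonium ring that becomes the oxepane when C6–O breaks); ring B closes as a six-membered ring through a chair in which the breaking C6–O bond is exocyclic and the enol π-bond endocyclic. C3 and C7 keep the configuration given by the epoxidation because their C–O bonds are never broken. C6 is inverted by backside attack, which with the E geometry of the former olefin puts the C6 methyl and C7–H trans-diaxial and makes rings A/B trans-fused. C11 is set by the chair, in which the Z enol silane places C12 equatorial, and since C11 is α to the new ketone any epimer can equilibrate to this more stable isomer. The step needs endo rather than exo opening of the terminal epoxide and attack at C6 rather than C7; both are secured by the tertiary, cation-stabilising carbons C2 and C6, while the regiochemically pure enol silane ensures that C11 and not C9 is the nucleophile. The hindered pyridine removes adventitious acid so that neither epoxide opens by a protic pathway, and the silyl group ends as the C3 protecting group.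

Step 6
Reactants: 10 (3R,5aR,6R,9aR)-6-[2-(benzyloxy)ethyl]-3-[(tert-butyldimethylsilyl)oxy]-2,2,5a-trimethyloctahydro-1-benzoxepin-7(2H)-one
Product: 11 (3R,5aR,6R,7S,9aR)-6-[2-(benzyloxy)ethyl]-3-[(tert-butyldimethylsilyl)oxy]-2,2,5a,7-tetramethyldecahydro-1-benzoxepin-7-ol
Conditions: MeMgBr, CeCl3, THF, −78 °C; aq. NH4Cl
Reagents that add atoms: methylmagnesium bromide, C[Mg]Br
Why: Cerium-mediated Grignard addition suppresses enolisation of the α-branched ketone. The axial face of C10 is blocked by the syn-axial C6 methyl, so methyl should enter equatorially and the new hydroxyl should be axial (10S), as with 3-axially substituted cyclohexanones.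

Step 7
Reactants: 11 (3R,5aR,6R,7S,9aR)-6-[2-(benzyloxy)ethyl]-3-[(tert-butyldimethylsilyl)oxy]-2,2,5a,7-tetramethyldecahydro-1-benzoxepin-7-ol
Product: 12 {[(3R,5aR,6R,7S,9aR)-6-[2-(benzyloxy)ethyl]-2,2,5a,7-tetramethyl-7-[(triethylsilyl)oxy]decahydro-1-benzoxepin-3-yl]oxy}(tert-butyl)dimethylsilane
Conditions: TESOTf, 2,6-lutidine, CH2Cl2, 0 °C → rt
Reagents that add atoms: triethylsilyl trifluoromethanesulfonate, CC[Si](CC)(CC)OS(=O)(=O)C(F)(F)F
Why: Silyl triflate silylation of the hindered tertiary alcohol; it must be capped before C13 becomes an iodide, because the free C10 alkoxide would close a tetrahydrofuran onto C13 and would quench the later organolithium.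

Step 8
Reactants: 12 {[(3R,5aR,6R,7S,9aR)-6-[2-(benzyloxy)ethyl]-2,2,5a,7-tetramethyl-7-[(triethylsilyl)oxy]decahydro-1-benzoxepin-3-yl]oxy}(tert-butyl)dimethylsilane
Product: 13 2-[(3R,5aR,6R,7S,9aR)-3-[(tert-butyldimethylsilyl)oxy]-2,2,5a,7-tetramethyl-7-[(triethylsilyl)oxy]decahydro-1-benzoxepin-6-yl]ethan-1-ol
Conditions: H2 (1 atm), Pd/C (10% Pd on carbon), EtOAc, rt
Reagents that add atoms: none
Why: Hydrogenolysis of the benzyl ether; the molecule has no olefin or other reducible group, so the silyl ethers, the ring-A ether and all stereocentres should be untouched.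

Step 9
Reactants: 13 2-[(3R,5aR,6R,7S,9aR)-3-[(tert-butyldimethylsilyl)oxy]-2,2,5a,7-tetramethyl-7-[(triethylsilyl)oxy]decahydro-1-benzoxepin-6-yl]ethan-1-ol
Product: 14 tert-butyl{[(3R,5aR,6R,7S,9aR)-6-(2-iodoethyl)-2,2,5a,7-tetramethyl-7-[(triethylsilyl)oxy]decahydro-1-benzoxepin-3-yl]oxy}dimethylsilane
Conditions: I2, PPh3, imidazole, CH2Cl2, 0 °C
Reagents that add atoms: iodine, II
Why: Appel-type iodination of the primary alcohol (SN2 at C13 on the oxyphosphonium salt); the imidazole-buffered conditions should leave both silyl ethers intact.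

Step 10
Reactants: 15 (S)-(+)-linalool [(3S)-3,7-dimethylocta-1,6-dien-3-ol]
Product: 16 (1S)-1-methylcyclopent-2-en-1-ol
Conditions: second-generation Grubbs catalyst RuCl2(=CHPh)(PCy3)(H2IMes) (0.5 mol%), CH2Cl2, 40 °C
Reagents that add atoms: none
Why: Ring-closing olefin metathesis between the vinyl group and the trisubstituted olefin expels 2-methylpropene and gives the ring-D carbons C18–C22 with the methyl on C19; the carbinol stereocentre is not involved and stays S.

Step 11
Reactants: 16 (1S)-1-methylcyclopent-2-en-1-ol; 17 2-methylpropanoyl chloride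
Product: 19 (1S)-1-methylcyclopent-2-en-1-yl 2-methylpropanoate, via lithium alkoxide 18 (not isolated)
Conditions: n-BuLi, THF, −78 °C; then 17, −78 → 0 °C
Reagents that add atoms: none
Why: O-Acylation of the lithium alkoxide of a tertiary allylic alcohol with an acid chloride at low temperature avoids the ionisation that acid catalysis would cause.

Step 12
Reactants: 19 (1S)-1-methylcyclopent-2-en-1-yl 2-methylpropanoate
Product: 21 2-methyl-2-[(1R)-3-methylcyclopent-2-en-1-yl]propanoic acid, via silyl ketene acetal 20 (not isolated)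
Conditions: LiN(i-Pr)2 (LDA), THF, −78 °C; Me3SiCl, −78 → 50 °C; then aq. HCl
Reagents that add atoms: none
Why: Ireland–Claisen rearrangement: ketene acetal 20 rearranges suprafacially through the only (boat-like) transition state the ring allows, so the C22–C23 bond forms on the face that held the ester oxygen. The S carbinol centre is thereby traded for the R centre at C22, while the quaternary C23 and the C14 carboxyl appear; the ketene acetal has two identical methyls, so its geometry is no issue.

Step 13
Reactants: 21 2-methyl-2-[(1R)-3-methylcyclopent-2-en-1-yl]propanoic acid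
Product: 22 2-methyl-2-[(1R)-3-methylcyclopent-2-en-1-yl]pentan-3-one
Conditions: EtLi (2.2 equiv), Et2O, 0 °C → rt; then aq. HCl
Reagents that add atoms: ethyllithium, [Li]CC
Why: Addition of an alkyllithium to a lithium carboxylate gives the ketone after hydrolysis of the stable gem-diolate; the neopentyl-type acid resists over-addition, and the ethyl group supplies C15 and its methyl.

Step 14
Reactants: 22 2-methyl-2-[(1R)-3-methylcyclopent-2-en-1-yl]pentan-3-one
Product: 23 2-methyl-2-[(1S,2S,5R)-5-methyl-6-oxabicyclo[3.1.0]hexan-2-yl]pentan-3-one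
Conditions: mCPBA, NaHCO3, CH2Cl2, 0 °C
Reagents that add atoms: 3-chloroperoxybenzoic acid, OOC(=O)c1cccc(Cl)c1
Why: Peracid epoxidation of the trisubstituted ring olefin is faster than Baeyer–Villiger oxidation of the hindered ketone and should occur anti to the bulky C22 substituent, placing the oxygen on the face where the C19 hydroxyl must end.

Step 15
Reactants: 23 2-methyl-2-[(1S,2S,5R)-5-methyl-6-oxabicyclo[3.1.0]hexan-2-yl]pentan-3-one
Product: 25 2,4-dimethyl-2-[(1S,2S,5R)-5-methyl-6-oxabicyclo[3.1.0]hexan-2-yl]hexane-3,5-dione (C4 epimers and enol), via lithium enolate 24 (not isolated)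
Conditions: LiN(i-Pr)2 (1.1 equiv), THF, −78 °C; then MeC(O)N(OMe)Me, −78 → −20 °C; aq. NH4Cl
Reagents that add atoms: N-methoxy-N-methylacetamide, CC(=O)N(C)OC
Why: C-Acylation of lithium enolate 24 (only C15 can be deprotonated, C23 being quaternary) with a Weinreb amide, whose chelated tetrahedral adduct prevents proton exchange and double acylation. At −78 °C the enolate should not open the epoxide, a five-membered enolendo closure being disfavoured.

Step 16
Reactants: 25 2,4-dimethyl-2-[(1S,2S,5R)-5-methyl-6-oxabicyclo[3.1.0]hexan-2-yl]hexane-3,5-dione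
Product: 27 (1R,3aR,8aR)-1-hydroxy-1,4,4,6-tetramethylhexahydroazulene-5,7(1H,6H)-dione (C6 epimers and enol), via diketone dianion 26 (not isolated)
Conditions: LiN(i-Pr)2 (2.3 equiv), THF, −78 → 0 °C; then DMPU, 0 → 40 °C; aq. NH4Cl
Reagents that add atoms: none
Why: γ-Alkylation of a 1,3-diketone dianion by an epoxide, here intramolecular (7-enolendo-exo-tet): the terminal carbanion C17 of 26, the only γ-position because C23 is quaternary, opens the epoxide at the less substituted C18 with inversion. Its tether sits on the face of C22 opposite the epoxide oxygen, so the ring fusion must be cis (18R) and the oxygen stays on C19 as the tertiary alcohol (19R). Attack by C15 instead would be a disfavoured five-membered enolendo closure.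

Step 17
Reactants: 27 (1R,3aR,8aR)-1-hydroxy-1,4,4,6-tetramethylhexahydroazulene-5,7(1H,6H)-dione
Product: 28 (1R,3aR,8aR)-1-hydroxy-7-methoxy-1,4,4,6-tetramethyl-2,3,3a,4,8,8a-hexahydroazulen-5(1H)-one
Conditions: Me3SiCHN2, MeOH/toluene (1:4), 0 °C → rt
Reagents that add atoms: (trimethylsilyl)diazomethane, C[Si](C)(C)C=[N+]=[N-]
Why: O-Methylation of the enolised 1,3-dione should occur on the oxygen of the less hindered carbonyl (C16, next to CH2), because the C14 oxygen is flanked by the gem-dimethyl C23 and the C15 methyl. C14 is left as the only carbonyl, under conditions too mild to dehydrate the tertiary alcohol.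

Step 18
Reactants: 28 (1R,3aR,8aR)-1-hydroxy-7-methoxy-1,4,4,6-tetramethyl-2,3,3a,4,8,8a-hexahydroazulen-5(1H)-one
Product: 29 (1R,3aR,8aR)-7-methoxy-1,4,4,6-tetramethyl-1-[(triethylsilyl)oxy]-2,3,3a,4,8,8a-hexahydroazulen-5(1H)-one
Conditions: TESOTf, 2,6-lutidine, CH2Cl2, −78 → 0 °C
Reagents that add atoms: triethylsilyl trifluoromethanesulfonate, CC[Si](CC)(CC)OS(=O)(=O)C(F)(F)F
Why: Silyl triflate silylation of the tertiary C19 alcohol removes the last acidic proton before the organolithium step; any transient O-silylation of the vinylogous ester reverts on aqueous work-up.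

Step 19
Reactants: 14 tert-butyl{[(3R,5aR,6R,7S,9aR)-6-(2-iodoethyl)-2,2,5a,7-tetramethyl-7-[(triethylsilyl)oxy]decahydro-1-benzoxepin-3-yl]oxy}dimethylsilane; 29 (1R,3aR,8aR)-7-methoxy-1,4,4,6-tetramethyl-1-[(triethylsilyl)oxy]-2,3,3a,4,8,8a-hexahydroazulen-5(1H)-one
Product: 32 7-{2-[(3R,5aR,6R,7S,9aR)-3-[(tert-butyldimethylsilyl)oxy]-2,2,5a,7-tetramethyl-7-[(triethylsilyl)oxy]decahydro-1-benzoxepin-6-yl]ethyl}-(3R,3aR,8aR)-3,6,8,8-tetramethyl-3-[(triethylsilyl)oxy]-2,3,3a,4,8,8a-hexahydroazulen-5(1H)-one, via alkyllithium 30 (not isolated), via lithium alkoxide 31 (not isolated)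
Conditions: 14, t-BuLi (2.1 equiv), Et2O/pentane, −78 °C; then 29, THF, −78 → 0 °C; then 1 M aq. HCl, THF, 0 °C
Reagents that add atoms: water, O
Why: Stork–Danheiser alkylative enone transposition: iodine–lithium exchange gives primary alkyllithium 30, which adds 1,2 to the vinylogous ester carbonyl C14 (no α-hydrogen on the C23 side); acid then turns carbinol 31 into the enone by loss of the C14 oxygen and hydrolysis of the enol ether. The C13–C14 bond, the tetrasubstituted C14=C15 olefin and the C16 carbonyl arise together, and the transient carbinol centre is lost, so no stereochemistry is at stake. Any tertiary silyl ether cleaved by the acid converges in step 20.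

Step 20
Reactants: 32 silyl-protected enone (name as in step 19)
Product: 33 7-{2-[(3R,5aR,6R,7S,9aR)-3,7-dihydroxy-2,2,5a,7-tetramethyldecahydro-1-benzoxepin-6-yl]ethyl}-(3R,3aR,8aR)-3-hydroxy-3,6,8,8-tetramethyl-2,3,3a,4,8,8a-hexahydroazulen-5(1H)-one
Conditions: Bu4NF (excess), THF, rt → 50 °C; aq. NH4Cl
Reagents that add atoms: none
Why: Fluoride-induced desilylation removes the secondary tert-butyldimethylsilyl ether and both tertiary triethylsilyl ethers in one operation; the enone, the ring-A ether and the tertiary alcohols should tolerate the reagent.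

Step 21
Reactants: 33 triol enone (name as in step 20)
Product: 34 (3R,5aR,6R,7S,9aR)-7-hydroxy-6-{2-[(1R,3aR,8aR)-1-hydroxy-1,4,4,6-tetramethyl-7-oxo-1,2,3,3a,4,7,8,8a-octahydroazulen-5-yl]ethyl}-2,2,5a,7-tetramethyldecahydro-1-benzoxepin-3-yl acetate
Conditions: Ac2O, pyridine, DMAP (cat.), CH2Cl2, 0 °C → rt
Reagents that add atoms: acetic anhydride, CC(=O)OC(C)=O
Why: Acylation with acetic anhydride/pyridine discriminates the single secondary alcohol (C3) from the two tertiary ones; because C16 is still a ketone, no other secondary hydroxyl competes.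

Step 22
Reactants: 34 acetoxy enone (name as in step 21)
Product: 35 (3R,5aR,6R,7S,9aR)-6-{2-[(1R,3aR,7R,8aR)-1,7-dihydroxy-1,4,4,6-tetramethyl-1,2,3,3a,4,7,8,8a-octahydroazulen-5-yl]ethyl}-7-hydroxy-2,2,5a,7-tetramethyldecahydro-1-benzoxepin-3-yl acetate (target)
Conditions: (S)-2-methyl-CBS-oxazaborolidine (1 equiv), BH3·SMe2, THF, −30 °C; then MeOH
Reagents that add atoms: none
Why: Corey–Bakshi–Shibata reduction: the (S)-oxazaborolidine should bind the ketone with the α-methylalkenyl side (C15) as the large group and deliver hydride to give the 16R alcohol by 1,2-reduction. Catalyst control is needed because the open convex face of the cis-fused ring system would otherwise be attacked; the acetate and the tetrasubstituted olefin are inert to borane at low temperature.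

## Compound list

1 | geranyl bromide [(2E)-1-bromo-3,7-dimethylocta-2,6-diene] | CC(C)=CCC/C(C)=C/CBr | starting material
2 | dimethyl (2-oxopropyl)phosphonate | CC(=O)CP(=O)(OC)OC | starting material
3 | sodium lithium dianion of 2 | [Na+].[Li+].C=C([O-])[CH-]P(=O)(OC)OC | intermediate
4 | dimethyl [(5E)-6,10-dimethyl-2-oxoundeca-5,9-dien-1-yl]phosphonate | COP(=O)(OC)CC(=O)CC/C=C(\C)CCC=C(C)C | intermediate
5 | (benzyloxy)acetaldehyde | O=CCOCc1ccccc1 | starting material
6 | (2E,7E)-1-(benzyloxy)-8,12-dimethyltrideca-2,7,11-trien-4-one | O=C(/C=C/COCc1ccccc1)CC/C=C(\C)CCC=C(C)C | intermediate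
7 | (2E)-1-(benzyloxy)-6-[(2R,3R)-3-{2-[(2R)-3,3-dimethyloxiran-2-yl]ethyl}-3-methyloxiran-2-yl]hex-2-en-4-one | O=C(/C=C/COCc1ccccc1)CC[C@H]1O[C@]1(C)CC[C@H]1OC1(C)C | intermediate
8 | triethyl{[(3Z)-6-(benzyloxy)-1-[(2R,3R)-3-{2-[(2R)-3,3-dimethyloxiran-2-yl]ethyl}-3-methyloxiran-2-yl]hex-3-en-3-yl]oxy}silane | CC[Si](CC)(CC)O/C(CC[C@H]1O[C@]1(C)CC[C@H]1OC1(C)C)=C\CCOCc1ccccc1 | intermediate
9 | bicyclic epoxonium triflate (O+ bonded to C2, C6 and C7; C3–OTBS) | CC[Si](CC)(CC)O/C(CC[C@H]1[O+]2[C@]1(C)CC[C@@H](O[Si](C)(C)C(C)(C)C)C2(C)C)=C\CCOCc1ccccc1.[O-]S(=O)(=O)C(F)(F)F | intermediate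
10 | (3R,5aR,6R,9aR)-6-[2-(benzyloxy)ethyl]-3-[(tert-butyldimethylsilyl)oxy]-2,2,5a-trimethyloctahydro-1-benzoxepin-7(2H)-one | CC(C)(C)[Si](C)(C)O[C@@H]1CC[C@]2(C)[C@@H](CCOCc3ccccc3)C(=O)CC[C@H]2OC1(C)C | intermediate
11 | (3R,5aR,6R,7S,9aR)-6-[2-(benzyloxy)ethyl]-3-[(tert-butyldimethylsilyl)oxy]-2,2,5a,7-tetramethyldecahydro-1-benzoxepin-7-ol | CC(C)(C)[Si](C)(C)O[C@@H]1CC[C@]2(C)[C@@H](CCOCc3ccccc3)[C@@](C)(O)CC[C@H]2OC1(C)C | intermediate
12 | 7-O-triethylsilyl ether of 11 | CC(C)(C)[Si](C)(C)O[C@@H]1CC[C@]2(C)[C@@H](CCOCc3ccccc3)[C@@](C)(O[Si](CC)(CC)CC)CC[C@H]2OC1(C)C | intermediate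
13 | 2-[(3R,5aR,6R,7S,9aR)-3-[(tert-butyldimethylsilyl)oxy]-2,2,5a,7-tetramethyl-7-[(triethylsilyl)oxy]decahydro-1-benzoxepin-6-yl]ethan-1-ol | CC(C)(C)[Si](C)(C)O[C@@H]1CC[C@]2(C)[C@@H](CCO)[C@@](C)(O[Si](CC)(CC)CC)CC[C@H]2OC1(C)C | intermediate
14 | tert-butyl{[(3R,5aR,6R,7S,9aR)-6-(2-iodoethyl)-2,2,5a,7-tetramethyl-7-[(triethylsilyl)oxy]decahydro-1-benzoxepin-3-yl]oxy}dimethylsilane | CC(C)(C)[Si](C)(C)O[C@@H]1CC[C@]2(C)[C@@H](CCI)[C@@](C)(O[Si](CC)(CC)CC)CC[C@H]2OC1(C)C | intermediate
15 | (S)-(+)-linalool [(3S)-3,7-dimethylocta-1,6-dien-3-ol] | C=C[C@@](C)(O)CCC=C(C)C | starting material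
16 | (1S)-1-methylcyclopent-2-en-1-ol | C[C@@]1(O)C=CCC1 | intermediate
17 | 2-methylpropanoyl chloride | CC(C)C(=O)Cl | starting material
18 | lithium (1S)-1-methylcyclopent-2-en-1-olate | [Li+].C[C@@]1([O-])C=CCC1 | intermediate
19 | (1S)-1-methylcyclopent-2-en-1-yl 2-methylpropanoate | CC(C)C(=O)O[C@]1(C)C=CCC1 | intermediate
20 | trimethylsilyl ketene acetal of 19 | CC(C)=C(O[Si](C)(C)C)O[C@]1(C)C=CCC1 | intermediate
21 | 2-methyl-2-[(1R)-3-methylcyclopent-2-en-1-yl]propanoic acid | CC1=C[C@H](C(C)(C)C(=O)O)CC1 | intermediate
22 | 2-methyl-2-[(1R)-3-methylcyclopent-2-en-1-yl]pentan-3-one | CC1=C[C@H](C(C)(C)C(=O)CC)CC1 | intermediate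
23 | 2-methyl-2-[(1S,2S,5R)-5-methyl-6-oxabicyclo[3.1.0]hexan-2-yl]pentan-3-one | C[C@@]12CC[C@@H](C(C)(C)C(=O)CC)[C@@H]1O2 | intermediate
24 | lithium (Z)-enolate of 23 | [Li+].C[C@@]12CC[C@@H](C(C)(C)/C([O-])=C/C)[C@@H]1O2 | intermediate
25 | 2,4-dimethyl-2-[(1S,2S,5R)-5-methyl-6-oxabicyclo[3.1.0]hexan-2-yl]hexane-3,5-dione | C[C@@]12CC[C@@H](C(C)(C)C(=O)C(C)C(C)=O)[C@@H]1O2 | intermediate
26 | dilithium dianion of 25 | [Li+].[Li+].C[C@@]12CC[C@@H](C(C)(C)C([O-])=C(C)C([O-])=C)[C@@H]1O2 | intermediate
27 | (1R,3aR,8aR)-1-hydroxy-1,4,4,6-tetramethylhexahydroazulene-5,7(1H,6H)-dione | O=C1C(C)C(=O)C[C@@H]2[C@@H](CC[C@@]2(C)O)C1(C)C | intermediate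
28 | (1R,3aR,8aR)-1-hydroxy-7-methoxy-1,4,4,6-tetramethyl-2,3,3a,4,8,8a-hexahydroazulen-5(1H)-one | O=C1C(C)=C(OC)C[C@@H]2[C@@H](CC[C@@]2(C)O)C1(C)C | intermediate
29 | 1-O-triethylsilyl ether of 28 | O=C1C(C)=C(OC)C[C@@H]2[C@@H](CC[C@@]2(C)O[Si](CC)(CC)CC)C1(C)C | intermediate
30 | primary alkyllithium from 14 | CC(C)(C)[Si](C)(C)O[C@@H]1CC[C@]2(C)[C@@H](CC[Li])[C@@](C)(O[Si](CC)(CC)CC)CC[C@H]2OC1(C)C | intermediate
31 | lithium alkoxide adduct of 30 and 29 (C14 epimers) | [Li+].CC(C)(C)[Si](C)(C)O[C@@H]1CC[C@]2(C)[C@@H](CCC3([O-])C(C)=C(OC)C[C@@H]4[C@@H](CC[C@@]4(C)O[Si](CC)(CC)CC)C3(C)C)[C@@](C)(O[Si](CC)(CC)CC)CC[C@H]2OC1(C)C | intermediate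
32 | silyl-protected enone (C3–OTBS, C10–OTES, C19–OTES, C16 ketone) | CC(C)(C)[Si](C)(C)O[C@@H]1CC[C@]2(C)[C@@H](CCC3=C(C)C(=O)C[C@@H]4[C@@H](CC[C@@]4(C)O[Si](CC)(CC)CC)C3(C)C)[C@@](C)(O[Si](CC)(CC)CC)CC[C@H]2OC1(C)C | intermediate
33 | triol enone | O[C@@H]1CC[C@]2(C)[C@@H](CCC3=C(C)C(=O)C[C@@H]4[C@@H](CC[C@@]4(C)O)C3(C)C)[C@@](C)(O)CC[C@H]2OC1(C)C | intermediate
34 | C3 acetate of 33 | CC(=O)O[C@@H]1CC[C@]2(C)[C@@H](CCC3=C(C)C(=O)C[C@@H]4[C@@H](CC[C@@]4(C)O)C3(C)C)[C@@](C)(O)CC[C@H]2OC1(C)C | intermediate
35 | CNP0157376.1 (name as in step 22) | CC(=O)O[C@@H]1CC[C@]2(C)[C@@H](CCC3=C(C)[C@H](O)C[C@@H]4[C@@H](CC[C@@]4(C)O)C3(C)C)[C@@](C)(O)CC[C@H]2OC1(C)C | target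

## Step count and least certain steps

Total: 22 steps. Longest linear sequence: 13 steps (steps 1–9 then 19–22; the ring C/D branch, steps 10–18 then 19–22, is equally long).

**Step 5 (key step).** The likeliest failure is silyl transfer to the internal epoxide oxygen before the terminal one. Carbocyclisation would then outrun oxacyclisation, and the C7 oxygen would end as a silyl ether that can no longer reach the terminal epoxide. Exo opening at C3 (a tetrahydropyran) and protodesilylation of the enol silane are lesser risks. The fallback closes the two rings in separate operations; it sets out from 8 and returns at 10. MeAlCl2 (CH2Cl2, −78 °C), which transfers no silyl group, triggers only the enol silane–epoxide carbocyclisation and gives hydroxy epoxide F1 with a free C7 hydroxyl. Camphorsulfonic acid (CH2Cl2, 0 °C) then closes ring A by endo opening of the terminal epoxide at the tertiary C2 to give oxepane alcohol F2. TBSOTf/2,6-lutidine returns to 10.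

**Step 16.** The seven-membered closure may be slow relative to base-induced isomerisation of the epoxide to an allylic alcohol and to O-alkylation by the C14 enolate oxygen, because the chelated dianion tends to hold C17 away from C18. The fallback replaces the intramolecular alkylation by an intermolecular opening followed by a Claisen ring closure; it sets out from 23 and returns at 27. Lithium ethoxyacetylide with BF3·OEt2 (THF, −78 °C) opens the epoxide at the less substituted C18 with inversion (the hindered ketone should be spared) to give ynol ether F3. Dilute H2SO4 in ethanol hydrates it to hydroxy ester F4. KOt-Bu (THF/t-BuOH) then closes ring C by condensation of the C15 enolate onto the C16 ester, the stabilised diketonate draining reversible aldol side-equilibria, to give 27.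

**Step 19.** Deprotonation of the vinylogous ester at C17 and slow addition to the crowded C14 carbonyl may compete, as may silyl migration within the organolithium. The fallback replaces carbonyl addition by cross-coupling; it sets out from 29 and 14 and returns at 32. Oxalyl chloride (CH2Cl2, 0 °C) converts 29 with carbonyl transposition into β-chloro enone F5 (chloride enters at the O-acylated C14; the methyl on the C16 oxygen is lost as chloromethane). Zinc dust with LiCl (THF) inserts into iodide 14 to give alkylzinc iodide F6. Negishi coupling (Pd(OAc)2, 2-dicyclohexylphosphino-2',6'-dimethoxybiphenyl, THF) joins them to 32.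

**Step 22.** Hydride must arrive on the concave face, against the substrate bias, so poor facial selectivity (a mismatched case) is the risk. The fallback sets the centre by inversion instead; it sets out from 34 and returns at 35. NaBH4/CeCl3 (MeOH, −78 °C), attacking the open convex face, gives the 16-epimeric alcohol F7. Mitsunobu inversion with chloroacetic acid (PPh3, diisopropyl azodicarboxylate) gives the 16R chloroacetate F8. K2CO3 (cat.) in MeOH at −20 °C removes the chloroacetate much faster than the hindered C3 acetate to give 35.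

## Further compounds

F1 | step 5 | hydroxy epoxide (ring B closed, C7–OH free, terminal epoxide intact) | CC1(C)O[C@@H]1CC[C@]1(C)[C@@H](CCOCc2ccccc2)C(=O)CC[C@H]1O
F2 | step 5 | oxepane alcohol (3-hydroxy analogue of 10) | O[C@@H]1CC[C@]2(C)[C@@H](CCOCc3ccccc3)C(=O)CC[C@H]2OC1(C)C
F3 | step 16 | ynol ether from opening of 23 at C18 | CCOC#C[C@@H]1[C@@H](CC[C@@]1(C)O)C(C)(C)C(=O)CC
F4 | step 16 | hydroxy ester (C17H2–C16O2Et on C18) | CCOC(=O)C[C@@H]1[C@@H](CC[C@@]1(C)O)C(C)(C)C(=O)CC
F5 | step 19 | β-chloro enone (C14–Cl, C16 ketone, C19–OTES) | ClC1=C(C)C(=O)C[C@@H]2[C@@H](CC[C@@]2(C)O[Si](CC)(CC)CC)C1(C)C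
F6 | step 19 | alkylzinc iodide from 14 | CC(C)(C)[Si](C)(C)O[C@@H]1CC[C@]2(C)[C@@H](CC[Zn]I)[C@@](C)(O[Si](CC)(CC)CC)CC[C@H]2OC1(C)C
F7 | step 22 | 16-epimer of 35 | CC(=O)O[C@@H]1CC[C@]2(C)[C@@H](CCC3=C(C)[C@@H](O)C[C@@H]4[C@@H](CC[C@@]4(C)O)C3(C)C)[C@@](C)(O)CC[C@H]2OC1(C)C
F8 | step 22 | 16R chloroacetate of 35 | CC(=O)O[C@@H]1CC[C@]2(C)[C@@H](CCC3=C(C)[C@H](OC(=O)CCl)C[C@@H]4[C@@H](CC[C@@]4(C)O)C3(C)C)[C@@](C)(O)CC[C@H]2OC1(C)C
A1 | alternative 1 | ring A/B C12 phenyl sulfone (C3–OTBS, C10–OTES) | CC(C)(C)[Si](C)(C)O[C@@H]1CC[C@]2(C)[C@@H](CS(=O)(=O)c3ccccc3)[C@@](C)(O[Si](CC)(CC)CC)CC[C@H]2OC1(C)C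
A2 | alternative 1 | ring C/D allylic bromide (C13–Br, C16–OTBS, C19–OTES) | BrCC1=C(C)[C@H](O[Si](C)(C)C(C)(C)C)C[C@@H]2[C@@H](CC[C@@]2(C)O[Si](CC)(CC)CC)C1(C)C
A3 | alternative 2 | (2E,5E,7R)-3,7,11-trimethyl-7-[(triethylsilyl)oxy]dodeca-2,5,10-trien-4-one (C13 as methyl) | C/C=C(\C)C(=O)/C=C/[C@](C)(O[Si](CC)(CC)CC)CCC=C(C)C
A4 | alternative 2 | hydroazulenone expected from A3 (C13 as methyl) | CC1=C(C)C(=O)C[C@@H]2[C@@H](CC[C@@]2(C)O[Si](CC)(CC)CC)C1(C)C
A5 | alternative 3 | Δ15 olefin with C14–H (one C14 epimer drawn; the centre is destroyed) | CC(=O)O[C@@H]1CC[C@]2(C)[C@@H](CC[C@@H]3C(C)=CC[C@@H]4[C@@H](CC[C@@]4(C)O)C3(C)C)[C@@](C)(O)CC[C@H]2OC1(C)C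
A6 | alternative 3 | 16-hydroperoxide of 35 | CC(=O)O[C@@H]1CC[C@]2(C)[C@@H](CCC3=C(C)[C@H](OO)C[C@@H]4[C@@H](CC[C@@]4(C)O)C3(C)C)[C@@](C)(O)CC[C@H]2OC1(C)C
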